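## Retrosynthetic overview
1. Target ⇒ Wittig olefination (Me2C=PPh3) of a C1 aldehyde that also carries the free propanoic acid chain (14). The isobutenyl group and the CH2CH2CO2H chain both come from opening one cyclohexene ring.
2. 14 ⇒ ozonolysis of the silyl enol ether in bicyclic adduct 13.
3. 13 ⇒ one intramolecular Diels–Alder reaction of silyloxydiene 12. It forms the cyclopentane and a cis-fused cyclohexene in one operation, setting quaternary C5 and C1. The cyclohexene is a removable second ring.
4. 12 ⇒ enone 11 ⇒ aldehyde 9 ⇒ the vinyl group of the Claisen product 4. An Ireland–Claisen rearrangement sets the C3/C4 trans diad.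
5. The umbelliferone ether is made early by Mitsunobu and carried intact.

**Assumptions (one line each)**
- The coumarin survives the mild, non-nucleophilic conditions of Steps 5–11.
- The chair transition state of Step 2 gives the anti diastereomer.

## Route

**Step 1**
Reactants: 1 (E)-but-2-en-1-ol; 2 3-methylbut-3-enoic acid
Product: 3 (E)-but-2-en-1-yl 3-methylbut-3-enoate
Conditions: EDC·HCl, DMAP, CH2Cl2, 0 °C → rt
Reagents that add atoms: none
Why: Steglich esterification joins the two cheap fragments; no stereocentre is formed.

**Step 2**
Reactants: 3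
Product: 4 (2R,3S)-3-methyl-2-(prop-1-en-2-yl)pent-4-enoic acid (anti)
Conditions: chiral B-bromodiazaborolidine (Corey type, enantiomer chosen to give 4), Et3N, toluene, −78 → 23 °C; aqueous work-up
Reagents that add atoms: none
Why: Proposed new method: the boron enolate of the β,γ-unsaturated ester rearranges through a chair [3,3] transition state. The (E)-crotyl geometry plus the Z-enolate gives the anti diad, and the chiral boron ligand sets the absolute sense. Closest known reaction: Corey's enantioselective Ireland–Claisen of crotyl propionates.

**Step 3**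
Reactants: 4
Product: 5 (2R,3S)-3-methyl-2-(prop-1-en-2-yl)pent-4-en-1-ol
Conditions: LiAlH4, Et2O, 0 °C
Reagents that add atoms: none
Why: Hydride reduction of the acid leaves both alkenes and both stereocentres untouched.

**Step 4**
Reactants: 5; 6 7-hydroxycoumarin (umbelliferone)
Product: 7 7-{[(2R,3S)-3-methyl-2-(prop-1-en-2-yl)pent-4-en-1-yl]oxy}coumarin
Conditions: PPh3, DIAD, THF, 0 °C → rt
Reagents that add atoms: 7-hydroxycoumarin, O=c1ccc2ccc(O)cc2o1 (reactant 6)
Why: Mitsunobu etherification is an SN2 on a primary carbon, so no stereocentre is affected.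

**Step 5**
Reactants: 7
Product: 8 primary alcohol (the vinyl group becomes CH2CH2OH)
Conditions: 9-BBN (1.05 equiv), THF, 0 °C → rt; then NaBO3·4H2O, THF/H2O, rt
Reagents that add atoms: sodium perborate, the source of the new O atom (active oxidant HOO−, SMILES OO)
Why: Hydroboration–oxidation; 9-BBN is selective for the monosubstituted vinyl group over the 1,1-disubstituted isopropenyl group, and the C–B to C–O conversion is anti-Markovnikov and stereochemically silent. The mild oxidant avoids opening the coumarin lactone.

**Step 6**
Reactants: 8
Product: 9 aldehyde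
Conditions: Dess–Martin periodinane, NaHCO3, CH2Cl2, rt
Reagents that add atoms: none
Why: Mild oxidation; the aldehyde's only stereocentre is β, so it cannot epimerise.

**Step 7**
Reactants: 9; 10 dimethyl (2-oxopropyl)phosphonate
Product: 11 (E)-enone
Conditions: LiCl, i-Pr2NEt, MeCN, rt
Reagents that add atoms: dimethyl (2-oxopropyl)phosphonate, COP(=O)(OC)CC(C)=O (reactant 10)
Why: Masamune–Roush Horner–Wadsworth–Emmons olefination gives the (E)-enone, which fixes the diene geometry needed for the Diels–Alder.

**Step 8**
Reactants: 11
Product: 12 2-(tert-butyldimethylsilyloxy)-1,3-diene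
Conditions: TBSOTf, Et3N, CH2Cl2, 0 °C; filter through basic alumina
Reagents that add atoms: TBSOTf, CC(C)(C)[Si](C)(C)OS(=O)(=O)C(F)(F)F
Why: Kinetic soft enolisation at the methyl ketone gives the cross-conjugated silyloxydiene (Rawal-type), an electron-rich diene for the next step.

**Step 9**
Reactants: 12
Product: 13 cis-fused silyl enol ether hydrindene
Conditions: toluene (0.02 M), BHT, 190 °C, sealed tube, 24 h
Reagents that add atoms: none
Why: Proposed new method: intramolecular Diels–Alder of a 1,3,8-nonatriene builds the cyclopentane and the cyclohexene together. The C3 methyl is pseudo-equatorial and the bulky CH2OAr group sits exo, so the diene adds to the dienophile face anti to CH2OAr. This gives the cis-fused adduct, with the new ring and the C3 methyl on the same face. It sets quaternary C5 and C1 in one operation. Closest known reaction: thermal IMDA of 2-siloxy-1,3,8-nonatrienes.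

**Step 10**
Reactants: 13
Product: 14 aldehyde bearing the free CH2CH2CO2H chain
Conditions: O3, CH2Cl2/MeOH, −78 °C; then PPh3; then 1 M citric acid work-up
Reagents that add atoms: ozone, [O-][O+]=O
Why: Ozonolysis cleaves the electron-rich enol ether selectively. The carbon bearing OTBS becomes the acid (the silyl ester hydrolyses) and the other carbon becomes the C1 aldehyde. The cyclohexene ring is thereby opened and no stereocentre is touched.

**Step 11**
Reactants: 14; 15 isopropyltriphenylphosphonium iodide
Product: 16 ferulsinaic acid
Conditions: 15, KHMDS (3.3 equiv each), THF, 0 °C; add 14 at −78 °C → rt; 1 M HCl work-up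
Reagents that add atoms: isopropyltriphenylphosphonium iodide, CC(C)[P+](c1ccccc1)(c1ccccc1)c1ccccc1.[I-] (reactant 15)
Why: Wittig olefination with Me2C=PPh3 converts the CHO into the CH=CMe2 group. The first equivalent of ylide only deprotonates the acid, and no new stereocentre is formed.

## Compound list
1 | (E)-but-2-en-1-ol | C/C=C/CO | starting material
2 | 3-methylbut-3-enoic acid | CC(=C)CC(=O)O | starting material
3 | (E)-but-2-en-1-yl 3-methylbut-3-enoate | C/C=C/COC(=O)CC(C)=C | intermediate
4 | (2R,3S)-3-methyl-2-(prop-1-en-2-yl)pent-4-enoic acid | C=C[C@H](C)[C@@H](C(=O)O)C(C)=C | intermediate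
5 | (2R,3S)-3-methyl-2-(prop-1-en-2-yl)pent-4-en-1-ol | C=C[C@H](C)[C@@H](CO)C(C)=C | intermediate
6 | 7-hydroxycoumarin (umbelliferone) | O=c1ccc2ccc(O)cc2o1 | starting material
7 | coumarinyl ether of 5 | C=C[C@H](C)[C@@H](COc2ccc3ccc(=O)oc3c2)C(C)=C | intermediate
8 | primary alcohol from hydroboration of 7 | OCC[C@H](C)[C@@H](COc2ccc3ccc(=O)oc3c2)C(C)=C | intermediate
9 | aldehyde | O=CC[C@H](C)[C@@H](COc2ccc3ccc(=O)oc3c2)C(C)=C | intermediate
10 | dimethyl (2-oxopropyl)phosphonate | COP(=O)(OC)CC(C)=O | starting material
11 | (E)-enone | CC(=O)/C=C/C[C@H](C)[C@@H](COc2ccc3ccc(=O)oc3c2)C(C)=C | intermediate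
12 | 2-(TBSO)-1,3-diene | C=C(O[Si](C)(C)C(C)(C)C)/C=C/C[C@H](C)[C@@H](COc2ccc3ccc(=O)oc3c2)C(C)=C | intermediate
13 | cis-fused silyl enol ether hydrindene | CC(C)(C)[Si](C)(C)OC2=C[C@@H]1C[C@H](C)[C@@H](COc3ccc4ccc(=O)oc4c3)[C@]1(C)CC2 | intermediate
14 | aldehyde–acid (ring-opened) | O=C[C@@H]1C[C@H](C)[C@@H](COc2ccc3ccc(=O)oc3c2)[C@]1(C)CCC(=O)O | intermediate
15 | isopropyltriphenylphosphonium iodide | CC(C)[P+](c1ccccc1)(c1ccccc1)c1ccccc1.[I-] | starting material
16 | ferulsinaic acid | CC(C)=C[C@@H]1C[C@H](C)[C@@H](COc2ccc3ccc(=O)oc3c2)[C@]1(C)CCC(=O)O | target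

## Totals
Total steps: 11. Longest linear sequence: 11 (from (E)-but-2-en-1-ol, 1).

## Three steps most likely to fail
1. **Step 9, the Diels–Alder.** The dienophile is unactivated and hindered, and the coumarin alkene could compete intermolecularly at 190 °C. The cis/trans fusion ratio and the face selectivity may also be poor.
   Fallback: use the dienoate version of the triene, made by Horner–Wadsworth–Emmons with triethyl 4-phosphonocrotonate in place of 10. Cyclise it at −20 °C with EtAlCl2, then ozonolyse, deformylate the α-formyl ester and hydrolyse the ester to reach 14.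
2. **Step 2, the asymmetric Claisen.** The boron-mediated Ireland–Claisen is unprecedented for an α-alkenyl ester, so the anti selectivity and enantiomeric excess are uncertain.
   Fallback: a chirality-transfer Ireland–Claisen of the 3-methylbut-3-enoate of enantiopure (E)-pent-3-en-2-ol (the enantiomer that delivers 4), followed by ethenolysis (Grubbs II, ethylene) to regenerate the vinyl group.
3. **Step 11, the Wittig olefination.** The strongly basic ylide may attack the coumarin, and the α-branched aldehyde next to the quaternary centre may epimerise at C1.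
   Fallback: protect the alcohol as its TBS ether in place of the coumarin ether in Step 4, then make the ester of the final acid. After the Wittig or a Julia–Kocienski olefination (isopropyl tetrazolyl sulfone, KHMDS), remove the TBS group (TBAF) and install umbelliferone by Mitsunobu. Finish with mild ester hydrolysis.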